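## The problem

Emmaosunin (12) is 5-hydroxy-3,6,7,8-tetramethoxy-2-(3-methoxyphenyl)-4H-chromen-4-one. It is a planar flavonol ether with no stereocentre, so the whole task is one of constitution. Ring B (3-methoxyphenyl) and ring C (3-methoxy-4-pyranone) are ordinary.

The difficulty lies in ring A, a benzene ring without hydrogen. C5, C6, C7, C8 and C8a all carry oxygen, and C4a carries the C4 carbonyl carbon. No simple arene has this pentaoxygenated pattern. Adding the oxygens one by one passes through ever more electron-rich phenols, which tend to be oxidised to quinones rather than substituted. Of the four contiguous oxygens on C5–C8, exactly one (O5) must stay free, so they have to be told apart.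

Several groups exclude rough treatment:
- Ring C opens with hydroxide and other hard nucleophiles at C2, and strong methylating agents alkylate its carbonyl oxygen.
- Strong Lewis acids strip the 3- and 5-ethers.
- The 5-hydroxy-8-methoxy pair is a hydroquinone monoether, which oxidants convert to the 5,8-quinone.

The feature that makes the key step possible is this. C5–C6–C7–C8 is a chain of four carbons with one oxygen each, which is the C4O4 skeleton of a squarate. The other two atoms of ring A, C4a and C8a, are also the C=C bond of ring C, that is C5=C6 of a monocyclic 4-pyranone. O5 and O8 are para to each other. This is the pattern left by ring expansion of a 4-alkoxy-4-alkenylcyclobutenone, whose single free hydroxyl comes from the ring carbonyl.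

## Retrosynthesis

**Ring A, 12 ⇒ 9.** The bond C4a–C5 is cut and C5 is rejoined to C8, which contracts ring A to the cyclobutenone 9.
- The neighbouring cuts are C–O bonds on ring A (late oxygenation) or the bonds of ring C (the classical flavone logic). Both leave the pentaoxygenated arene unsolved.
- This cut removes the arene altogether. Compound 9 is an isomer of 12 that holds every atom and every methyl group, but no benzene ring A and no fused bicycle.
- The forward reaction needs only heat. It opens 9 to the dienylketene 10, closes it to the dienone 11, and enolises 11 to 12.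
- Three things are asked of it. The methoxy group on C4 of the cyclobutenone must rotate outward. The ketene must close on the pyranone C=C bond. The one oxygen without a methyl group must end at C5.

**Joining the halves, 9 ⇒ 5 + 6.** The bond C8–C8a (cyclobutenone C4 to pyranone C6) and the O8–CH3 bond are cut. This gives the pyranone 5, dimethyl squarate 6 and a methyl cation equivalent.
- The neighbouring choice joins 6 to pyranone C5 (the future C4a–C5 bond). That would need a halogen at C5. It would pass through a β-alkoxyvinyl metal that can open by elimination. It would also place the carbinol oxygen at O5, the one that must not be methylated.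
- Joining at C6 uses the most acidic C–H bond of 5 directly, through 7. It places the carbinol oxygen of 8 at O8, where a methyl group is wanted.
- Compound 6 has two equivalent carbonyl groups, so the addition raises no regiochemical question.
- The twenty-carbon target falls into a thirteen-carbon pyranone and a commercial C6 unit.
- There is a built-in safeguard. If the carbinol is left free, attachment at C5 or at C6 leads to the same 5,8-hydroquinone.

**Ring B, 5 ⇒ 3 + 4.** The biaryl-type bond C2–C1' is cut.
- Building ring C from an open-chain triketone equivalent would need a regiodefined acylation of an α-methoxy ketone enolate. It would also need a non-commercial alkoxyenone.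
- A cross-coupling of the vinylogous acyl bromide 3 with the commercial boronic acid 4 places the aryl group unambiguously.
- The forward reaction must be faster than hydrolysis of the C2–Br bond.

**Pyranone core, 3 ⇒ 2 ⇒ 1.** The O3–CH3 and C2–Br bonds are cut back to commercial 1.
- The enolic 3-hydroxyl of 1 activates only C2, so an electrophilic bromine source should give 2.
- Bromination comes before methylation because the free enol is what directs it.

## Roads not taken

**Alternative 1:** This is the route most chemists would draw first. Ring C is cut at O1–C2, C2–C3 and C3–O.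
- Forward sequence: 1-(2-hydroxy-3,4,5,6-tetramethoxyphenyl)ethan-1-one A1 is condensed with the ring B aldehyde to the chalcone A2. An Algar–Flynn–Oyamada oxidation gives the flavonol A3. Methylation of O3 and Lewis-acid cleavage of the 5-methyl ether follow.
- Why it loses: all the difficulty is pushed into A1, which is not a simple building block and needs a chain of arene oxidations. A2 carries a 6'-methoxy group, the substitution that diverts the alkaline peroxide cyclisation toward five-membered ring closure (aurones). The free O5 is regained only by removing a methyl group that was put on earlier, in competition with the 3-ether. The chosen plan builds the ring with its oxygens already differentiated and is much shorter.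

**Alternative 2:** The C8–O and C6–O bonds are cut (late C–H oxygenation).
- Forward sequence: the phloroglucinol-type flavone 5-hydroxy-3,7-dimethoxy-2-(3-methoxyphenyl)-4H-chromen-4-one A4 undergoes an Elbs persulfate oxidation (K2S2O8, aqueous KOH), or an anodic methoxylation, para to O5. This gives the 5,8-quinol A5, which is then partially methylated.
- Why it loses: the phenolate that must attack the oxidant is tied up in the chelate with C4=O. The alkaline medium threatens ring C. After C8 is oxidised, C6 still lacks its oxygen and has no para phenol to direct a second oxidation, and the ring is by then a hydroquinone ether prone to over-oxidation. Two separate C–H oxidations plus two methylations replace what one ring construction delivers.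

**Alternative 3:** Ring A is cut into carbene carbon, alkyne and CO (Dötz benzannulation).
- Forward sequence: the Fischer carbene complex A6, (CO)5Cr=C(OMe)(pyranonyl), is made from 7 with Cr(CO)6 and a methylating agent. It reacts with dimethoxyacetylene A7. The mapping is correct: the carbene carbon becomes C8–OMe, the CO becomes C5–OH and the alkyne becomes C6/C7.
- Why it loses: A7 is not a reagent that can be stored or handled. Bulkier dialkoxyalkynes that can be handled would bring in alkyl groups that must later be exchanged. The reaction needs stoichiometric chromium, and acceptor-substituted alkenyl carbene complexes are prone to five-membered ring formation without CO insertion. The metal-free dienylketene 10 is the same kind of intermediate, and 6 supplies alkyne, CO and carbene carbon together as one bench-stable solid.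

Key step: step 5

Remark: 12 has no stereocentre. Compounds 8, 9 and 11 hold one stereocentre each, form as racemates and lose it on the way to 12, so their SMILES carry no descriptor. C2–C8a refers to the flavone numbering of 12, and "pyranone C5/C6" refers to the numbering of 5.

## Steps

Step 1
Reactants: 1 3-hydroxy-4H-pyran-4-one (pyromeconic acid)
Product: 2 2-bromo-3-hydroxy-4H-pyran-4-one
Conditions: NBS (1.0 equiv), MeCN, 0 °C to rt, dark
Reagents that add atoms: N-bromosuccinimide, O=C1CCC(=O)N1Br
Why: Electrophilic bromination of an enol; the 3-hydroxyl makes C2 its enolic carbon, the position at which 3-hydroxy-4-pyranones are halogenated, hydroxymethylated and aminomethylated, while C5 and C6 belong to the unactivated vinylogous ester half.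

Step 2
Reactants: 2 2-bromo-3-hydroxy-4H-pyran-4-one
Product: 3 2-bromo-3-methoxy-4H-pyran-4-one
Conditions: MeI, K2CO3, acetone, 40 °C
Reagents that add atoms: iodomethane, CI
Why: Williamson O-methylation of the acidic enolic hydroxyl under a mild carbonate base; the soft alkylating agent does not touch the pyranone carbonyl oxygen and no hydroxide is present to attack C2.

Step 3
Reactants: 3 2-bromo-3-methoxy-4H-pyran-4-one; 4 3-methoxyphenylboronic acid
Product: 5 3-methoxy-2-(3-methoxyphenyl)-4H-pyran-4-one
Conditions: Pd(dppf)Cl2 (3 mol %), K3PO4, 1,4-dioxane/H2O 10:1, 80 °C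
Reagents that add atoms: none
Why: Suzuki–Miyaura coupling; the C2–Br bond is a vinylogous acyl bromide and should add readily to zerovalent palladium, as 2-halo-3-alkoxypyranones and 2-halochromones do. The small amount of water and the mild phosphate base are chosen to spare ring C.

Step 4
Reactants: 5 3-methoxy-2-(3-methoxyphenyl)-4H-pyran-4-one; 6 dimethyl squarate (3,4-dimethoxycyclobut-3-ene-1,2-dione)
Product: 9 2,3,4-trimethoxy-4-[5-methoxy-6-(3-methoxyphenyl)-4-oxo-4H-pyran-2-yl]cyclobut-2-en-1-one (racemic), via 6-lithiopyranone 7 (not isolated), via lithium alkoxide 8 (not isolated)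
Conditions: TMPH, n-BuLi, THF, −78 °C, then 5; transfer into 6 (1.2 equiv), THF, −78 °C; MeOTf (1.2 equiv), −78 to 0 °C
Reagents that add atoms: methyl trifluoromethanesulfonate, COS(=O)(=O)C(F)(F)F
Why: Deprotonative lithiation at the C–H next to the ring oxygen, the site at which chromones (at C2) and cyclic enol ethers are metalated by hindered amide bases; 7 has no β-leaving group. 1,2-Addition of organolithiums to 6 and trapping of the tertiary alkoxide with MeOTf is the standard entry to 4-alkoxycyclobutenones, and the equivalence of the two carbonyl groups of 6 removes any regiochemical question.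

Step 5
Reactants: 9 2,3,4-trimethoxy-4-[5-methoxy-6-(3-methoxyphenyl)-4-oxo-4H-pyran-2-yl]cyclobut-2-en-1-one
Product: 12 emmaosunin (5-hydroxy-3,6,7,8-tetramethoxy-2-(3-methoxyphenyl)-4H-chromen-4-one), via dienylketene 10 (not isolated), via cyclohexadienone 11 (not isolated)
Conditions: toluene (0.02 M), reflux, Ar
Reagents that add atoms: none
Why: Proposed new method: heat opens 9 by conrotatory 4π cleavage of the C1–C4 bond of the cyclobutenone, and the donor methoxy group on C4 rotates outward (torquoselectivity), which places the pyranonyl group cis to the ketene in 10. Ring A, the only ring closed, then forms by a disrotatory 6π electrocyclisation of the dienylketene, the ketene carbon bonding to pyranone C5 (the new bond C5–C4a of 12). The termini are matched in polarity, since the ketene carbon is electrophilic and pyranone C5 is the nucleophilic α-carbon of a vinylogous ester, and only the weak cyclic conjugation of a 4-pyranone is interrupted, less than that of the benzene or furan rings that take part in the known cases. Dienone 11 carries its hydrogen at C4a between two carbonyl groups and should enolise at once to the hydrogen-bonded 5-phenol, which drains the reversible steps toward 12. The closest known reaction type is the Moore–Liebeskind ring expansion of 4-aryl-, 4-heteroaryl- and 4-(1-alkoxyalkenyl)-4-alkoxycyclobutenones to hydroquinone monoethers; the C=C bond of a 4-pyranone has not served as the 2π partner, hence the label. The selectivity needed is constitutional, namely which of the four contiguous oxygens stays free, and the substrate fixes it: the cyclobutenone carbonyl, the only oxygen without methyl, ends at C5 next to C4a, and the carbinol ether ends at C8 next to C8a. No stereocentre is set, as C4 of 9 and C4a of 11 both become trigonal in 12.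

## Compound list

1 | 3-hydroxy-4H-pyran-4-one (pyromeconic acid) | Oc1coccc1=O | starting material
2 | 2-bromo-3-hydroxy-4H-pyran-4-one | Oc1c(Br)occc1=O | intermediate
3 | 2-bromo-3-methoxy-4H-pyran-4-one | COc1c(Br)occc1=O | intermediate
4 | 3-methoxyphenylboronic acid | COc1cccc(B(O)O)c1 | starting material
5 | 3-methoxy-2-(3-methoxyphenyl)-4H-pyran-4-one | COc1cccc(-c2occc(=O)c2OC)c1 | intermediate
6 | dimethyl squarate (3,4-dimethoxycyclobut-3-ene-1,2-dione) | COC1=C(OC)C(=O)C1=O | starting material
7 | 6-lithio-3-methoxy-2-(3-methoxyphenyl)-4H-pyran-4-one | COc1cccc(-c2oc([Li])cc(=O)c2OC)c1 | intermediate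
8 | lithium 2,3-dimethoxy-1-[5-methoxy-6-(3-methoxyphenyl)-4-oxo-4H-pyran-2-yl]-4-oxocyclobut-2-en-1-olate (racemic) | [Li]OC1(C(OC)=C(OC)C1=O)c1cc(=O)c(OC)c(-c2cccc(OC)c2)o1 | intermediate
9 | 2,3,4-trimethoxy-4-[5-methoxy-6-(3-methoxyphenyl)-4-oxo-4H-pyran-2-yl]cyclobut-2-en-1-one (racemic) | COC1=C(OC)C(OC)(c2cc(=O)c(OC)c(-c3cccc(OC)c3)o2)C1=O | intermediate
10 | (3Z)-2,3,4-trimethoxy-4-[5-methoxy-6-(3-methoxyphenyl)-4-oxo-4H-pyran-2-yl]buta-1,3-dien-1-one | O=C=C(OC)/C(OC)=C(OC)\c1cc(=O)c(OC)c(-c2cccc(OC)c2)o1 | intermediate
11 | 3,6,7,8-tetramethoxy-2-(3-methoxyphenyl)-4aH-chromene-4,5-dione (racemic) | COC1=C(OC)C(=O)C2C(=O)C(OC)=C(c3cccc(OC)c3)OC2=C1OC | intermediate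
12 | emmaosunin, 5-hydroxy-3,6,7,8-tetramethoxy-2-(3-methoxyphenyl)-4H-chromen-4-one | COc1cccc(-c2oc3c(OC)c(OC)c(OC)c(O)c3c(=O)c2OC)c1 | target

## Step count and least certain steps

Total step count: 5. Longest linear sequence: 5 steps (1 → 2 → 3 → 5 → 9 → 12).

**Step 5 (key step, Proposed new method).**
- What may go wrong: the ketene may be consumed by routes other than the 6π closure, namely reclosure, dimerisation or capture by traces of water. This becomes likely if the acceptor-substituted pyranone C=C bond is too reluctant a partner, or if the conformer that turns C5 rather than the ring oxygen toward the ketene is poorly populated.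
- Fallback: known chemistry, setting out from 6 and returning at 12. It keeps the squarate as the source of the oxygen pattern but builds ring C in the classical way.
- 1-Methoxyvinyllithium (methyl vinyl ether, t-BuLi) is added to 6 and the alkoxide is trapped with MeOTf to give 2,3,4-trimethoxy-4-(1-methoxyvinyl)cyclobut-2-en-1-one F1.
- Thermolysis of F1 in toluene, a known ring expansion of the 4-(1-alkoxyalkenyl) class, gives 2,3,4,5-tetramethoxyphenol F2.
- Ortho-acylation at the only free position with methoxyacetyl chloride and BF3·OEt2 gives 1-(2-hydroxy-3,4,5,6-tetramethoxyphenyl)-2-methoxyethan-1-one F3.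
- Allan–Robinson condensation with 3-methoxybenzoic anhydride and sodium 3-methoxybenzoate gives 3,5,6,7,8-pentamethoxy-2-(3-methoxyphenyl)-4H-chromen-4-one F4.
- BCl3 in CH2Cl2 at low temperature cleaves the peri 5-methyl ether through the six-membered boron chelate to give 12.

**Step 4.**
- What may go wrong: the lithiated pyranone may add to not yet metalated 5 at C6. Part of the metalation may occur at C5 under the direction of the carbonyl group, followed by ring opening through β-elimination. Excess MeOTf may alkylate the pyranone carbonyl oxygen.
- Fallback: sets out from 5 and returns at 12. It drops both the deprotonation and the alkoxide methylation, and differentiates the hydroxyls after ring construction.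
- Iodination at C5 with I2 and (NH4)2Ce(NO3)6 in MeCN, the method used for C3 of methoxyflavones, gives 5-iodo-3-methoxy-2-(3-methoxyphenyl)-4H-pyran-4-one F5.
- Iodine–magnesium exchange with iPrMgCl·LiCl at −40 °C follows, as known for 5-iodo-1,3-dioxin-4-ones. The magnesium species resists elimination better than a lithium one. Addition to 6 and a proton quench give 4-hydroxy-2,3-dimethoxy-4-[5-methoxy-6-(3-methoxyphenyl)-4-oxo-4H-pyran-3-yl]cyclobut-2-en-1-one F6.
- Thermolysis gives 5,8-dihydroxy-3,6,7-trimethoxy-2-(3-methoxyphenyl)-4H-chromen-4-one F7. This is the same ring because 6 is symmetric; here the carbinol carbon becomes C5 and the ketene carbon becomes C8.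
- Me2SO4 (1 equiv) and K2CO3 in acetone methylate the free 8-hydroxyl while the chelated 5-hydroxyl stays untouched, giving 12.

**Step 3.**
- What may go wrong: the vinylogous acyl bromide may be hydrolysed, or ring C opened by the aqueous base, in competition with transmetalation. Protodeboronation of 4 is also possible.
- Fallback: sets out from 4 and returns at 5. It forms the aryl–carbon bond before ring C exists and also bypasses steps 1 and 2.
- Rhodium-catalysed 1,2-addition of 4 to furfural (Rh(acac)(CO)2, dppf, DME/H2O) gives furan-2-yl(3-methoxyphenyl)methanol F8.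
- Achmatowicz oxidation (NBS, aqueous THF, NaHCO3) gives 6-hydroxy-2-(3-methoxyphenyl)-2H-pyran-3(6H)-one F9.
- Bromination–dehydrobromination (Br2, then Et3N) gives 4-bromo-6-hydroxy-2-(3-methoxyphenyl)-2H-pyran-3(6H)-one F10.
- Hot aqueous acid, the sequence by which 2-alkyl-3-hydroxy-4-pyranones are made from furyl carbinols, gives 3-hydroxy-2-(3-methoxyphenyl)-4H-pyran-4-one F11.
- MeI and K2CO3 convert F11 into 5.

## Further compounds

F1 | step 5 | 2,3,4-trimethoxy-4-(1-methoxyvinyl)cyclobut-2-en-1-one (racemic) | COC(=C)C1(OC)C(OC)=C(OC)C1=O
F2 | step 5 | 2,3,4,5-tetramethoxyphenol | COc1cc(O)c(OC)c(OC)c1OC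
F3 | step 5 | 1-(2-hydroxy-3,4,5,6-tetramethoxyphenyl)-2-methoxyethan-1-one | COCC(=O)c1c(O)c(OC)c(OC)c(OC)c1OC
F4 | step 5 | 3,5,6,7,8-pentamethoxy-2-(3-methoxyphenyl)-4H-chromen-4-one | COc1cccc(-c2oc3c(OC)c(OC)c(OC)c(OC)c3c(=O)c2OC)c1
F5 | step 4 | 5-iodo-3-methoxy-2-(3-methoxyphenyl)-4H-pyran-4-one | COc1cccc(-c2occ(I)c(=O)c2OC)c1
F6 | step 4 | 4-hydroxy-2,3-dimethoxy-4-[5-methoxy-6-(3-methoxyphenyl)-4-oxo-4H-pyran-3-yl]cyclobut-2-en-1-one (racemic) | COC1=C(OC)C(O)(c2coc(-c3cccc(OC)c3)c(OC)c2=O)C1=O
F7 | step 4 | 5,8-dihydroxy-3,6,7-trimethoxy-2-(3-methoxyphenyl)-4H-chromen-4-one | COc1cccc(-c2oc3c(O)c(OC)c(OC)c(O)c3c(=O)c2OC)c1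
F8 | step 3 | furan-2-yl(3-methoxyphenyl)methanol (racemic) | COc1cccc(C(O)c2ccco2)c1
F9 | step 3 | 6-hydroxy-2-(3-methoxyphenyl)-2H-pyran-3(6H)-one (mixture of anomers) | COc1cccc(C2OC(O)C=CC2=O)c1
F10 | step 3 | 4-bromo-6-hydroxy-2-(3-methoxyphenyl)-2H-pyran-3(6H)-one (mixture of anomers) | COc1cccc(C2OC(O)C=C(Br)C2=O)c1
F11 | step 3 | 3-hydroxy-2-(3-methoxyphenyl)-4H-pyran-4-one | COc1cccc(-c2occc(=O)c2O)c1
A1 | alternative 1 | 1-(2-hydroxy-3,4,5,6-tetramethoxyphenyl)ethan-1-one | CC(=O)c1c(O)c(OC)c(OC)c(OC)c1OC
A2 | alternative 1 | (E)-1-(2-hydroxy-3,4,5,6-tetramethoxyphenyl)-3-(3-methoxyphenyl)prop-2-en-1-one | COc1cccc(/C=C/C(=O)c2c(O)c(OC)c(OC)c(OC)c2OC)c1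
A3 | alternative 1 | 3-hydroxy-5,6,7,8-tetramethoxy-2-(3-methoxyphenyl)-4H-chromen-4-one | COc1cccc(-c2oc3c(OC)c(OC)c(OC)c(OC)c3c(=O)c2O)c1
A4 | alternative 2 | 5-hydroxy-3,7-dimethoxy-2-(3-methoxyphenyl)-4H-chromen-4-one | COc1cccc(-c2oc3cc(OC)cc(O)c3c(=O)c2OC)c1
A5 | alternative 2 | 5,8-dihydroxy-3,7-dimethoxy-2-(3-methoxyphenyl)-4H-chromen-4-one | COc1cccc(-c2oc3c(O)c(OC)cc(O)c3c(=O)c2OC)c1
A6 | alternative 3 | pentacarbonyl{methoxy[5-methoxy-6-(3-methoxyphenyl)-4-oxo-4H-pyran-2-yl]carbene}chromium, (CO)5Cr=C(OMe)(pyranonyl) | COC(=[Cr])c1cc(=O)c(OC)c(-c2cccc(OC)c2)o1.[C-]#[O+].[C-]#[O+].[C-]#[O+].[C-]#[O+].[C-]#[O+]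
A7 | alternative 3 | dimethoxyacetylene | COC#COC
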